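The data were generated by integration from invented constants, and the scatter is random.

I answer yes to your quick question, and I do not take that answer straight from the late readings.

| flask | left-handed substrate | right-handed substrate | partner | protic impurity | free catalyst | remark | time |
|---|---|---|---|---|---|---|---|
| zeta | 0.89 M | 0.89 M | 3 equiv | 0.022 M | 0.33 mol% | run made earlier |  |
| beta | 0.89 M | 0.89 M | 3 equiv | 0.089 M | 0.33 mol% | run made earlier |  |
| flask | 0.89 M | 0.89 M | 3.00 equiv | 0.0445 M | 0.33 mol% |  | 5.0 h |

| run | time / h | right-handed substrate / % | left-handed substrate / % | left-handed product / % |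
|---|---|---|---|---|
| zeta | 0.833 | 6.8 | 4.2 | 47.3 |
| zeta | 1.50 | 3.9 | 0.7 | 49.4 |
| zeta | 2.50 | 3.1 | 0.2 | 48.3 |
| zeta | 3.00 | 2.6 | 0.7 | 48.5 |
| zeta | 4.00 | 2.2 | 0 | 48.9 |
| beta | 0.333 | 17.1 | 20.8 | 30.3 |
| beta | 1.00 | 6.4 | 1.5 | 48.2 |
| beta | 2.00 | 3.1 | 0 | 48.7 |
| beta | 3.00 | 2.4 | 0.3 | 48.0 |
| beta | 4.00 | 2.3 | 0 | 49.3 |

(each reading ± 0.5 percentage points)

- free catalyst is single-handed; left-handed substrate and right-handed substrate are mirror images of each other, charged as a racemate, each of them at the stated concentration

1. whether the excess of right-handed substrate over left-handed substrate among what is left of the two reaches 95 % by 5.0 h (yes / no)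
2. the highest excess of right-handed substrate over left-handed substrate among what is left of the two up to 5.0 h

I start from what the question demands. For the wanted excess, the left-handed substrate may stand at a fraction of the right-handed substrate no greater than one minus the excess over one plus the excess:

ρ = 0.0256

The beta run's last reading of right-handed substrate is 2.3 % of the charge, so the left-handed substrate may be 0.0590 % of the charge, which is less than the scatter of 0.5 percentage points. A remainder that small cannot be read directly, so I reckon it as a correction. Starting from the beta reading at 1.00 h, I ask what selectivity factor it needs: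

needed factor = ln(1.5 % / 0.0590 %) / ln(6.4 % / 2.3 %) = 3.16

This needed factor is the log fall of the left-handed substrate divided by the log fall of the right-handed substrate across a window. In the beta run, the factor read is 0.817 up to the first reading, then 2.68 in the next window, still short of the need but climbing. The zeta run climbs too, from 1.24 to 3.22, though that last value rests on a faint reading. The flask's protic impurity lies between the two runs, so I expect the climb to carry on and commit to yes, with a top above 95 %.

The forecast says no with a top of 90 %, on a late plateau that “looks like a plateau from equilibrium or catalyst death”; the flask gives yes, with a top of 99.9 %.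

    free catalyst + left-handed substrate ⇌ catalyst intermediate A (K = 11.0 M⁻¹, k = 0.460 M⁻¹ s⁻¹)
    free catalyst + right-handed substrate ⇌ catalyst intermediate B (K = 1.20 M⁻¹, k = 4.40 M⁻¹ s⁻¹)
    partner + catalyst intermediate A → free catalyst + left-handed product (k = 0.750 M⁻¹ s⁻¹)
    partner + catalyst intermediate B → free catalyst + right-handed product (k = 0.300 M⁻¹ s⁻¹)
    partner → decomposed reagent (k = 1.90 × 10⁻⁴ s⁻¹)
    partner + protic impurity → quenched reagent (k = 0.00530 M⁻¹ s⁻¹)
    left-handed product ⇌ right-handed product (k = 8.30 × 10⁻⁵ s⁻¹)

The flask reaches the wanted excess at 2.00 h, with 3.11 % of the charge still standing as right-handed substrate. Between 0.500 h and 2.50 h, the flask's left-handed substrate falls from 12.0 % to 0.0204 % and its right-handed substrate from 11.6 % to 2.68 %. The window factor of the flask is therefore 4.35, above the needed 3.16.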